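## Analysis of the target

The target is a C30 bis-oxepane in which two bicyclic units are joined by the C12–C13 ethylene bridge. Atoms are numbered along the main chain from the methylene-bearing carbon C1 to the carbinol carbon C24, with O5 and O20 as ring oxygens: ring A is the cyclohexane C1–C4, C10, C11; ring B the oxepane C4, O5, C6–C10; ring C the cyclohexane C14, C15, C21–C24; ring D the oxepan-3-one C15–C19, O20, C21. There are eight stereocentres (4S, 7S, 10S, 11R, 14S, 15S, 21S, 24R); both ring fusions are trans, the angular methyl groups on the quaternary carbons C10 and C15 are axial, the chain carbons C12 and C13 are equatorial on C11 and C14, and the C24 hydroxyl is axial and syn to the C15 methyl. Read from C11 to C1 and from C14 to C24, rings A/B and rings C/D are the same trans-fused 2,2-dimethyl-perhydro-1-benzoxepine with the same absolute configuration (C10 ≡ C15, C4 ≡ C21, C11 ≡ C14); they differ only in oxidation level (C7 carbinol against C18 ketone, C1 methylene against C24 methyl carbinol). Sensitive groups are the 1,1-disubstituted alkene (acid, hydrogenation), the tertiary alcohol (elimination) and the C18 ketone, whose α-carbon C19 carries the ether oxygen, so that electron-transfer reductants would cleave C19–O20. The difficulty lies in two seven-membered ethers with a fully substituted carbon next to oxygen, in the quaternary centres C10 and C15 beside the ring-fusion ether carbons, and in bond formation at the neopentyl carbons C11 and C14. The strategy rests on the segment O20–C19(CH3)2–C18(=O)–C17 of ring D: with a temporary C17–C21 bond it is a 2,2-dimethyl-3(2H)-furanone, an enone whose β-carbon C21 can be joined to C15 by light while C16 closes onto C17.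

## Retrosynthetic reasoning

**Oxidation level at C18 and C7 (32 ⇐ 31 ⇐ 30 ⇐ 29).** No skeletal bond is cut. The C18 ketone cannot be present during the methyl addition at C24 or the enolate chemistry at C14, so it is traced back to a protected 18S carbinol. C18 carries a 4-methoxybenzyl ether and C7 a silyl ether, so that C18 can be unmasked and oxidized in 30 while C7 stays covered; the silyl group leaves last.

**C24–CH3 (29 ⇐ 28).** The methyl group is removed to leave the C24 ketone, which is also the group that activates C14. Forward, a methyl nucleophile has to enter equatorially, away from the axial C15 methyl that blocks the axial trajectory; this puts the hydroxyl axial, as in 24R.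

**C13–C14 (28 ⇐ 27 ⇐ 24 + 21).** This is the central cut. It is made here and not at C11–C12 or C12–C13 because C14 is α to the C24 carbonyl and because it divides the molecule into two pieces of the same skeleton, with C13 as an aldehyde. A ketone such as 23 has two α-methylene groups, and base would take a proton from C23 rather than from the neopentyl C14. That preference is turned to use: it introduces the C22=C23 double bond of 24, after which C14 is the only enolizable position. The extra double bond is removed together with the exocyclic C13=C14 bond of 27, and protonation of the resulting enolate anti to the C15 methyl sets C14.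

**Left half (21 ⇐ 20 ⇐ 19 ⇐ 18 ⇐ 14 + 15).** The C1 methylene is taken back to the C1 ketone and the C11–C12 bond to an aldol condensation of enone 14 with the two-carbon aldehyde ester 15. This is the same sequence as the union, applied to the same skeleton, so C11 is set by the same protonation anti to the C10 methyl.

**Divergence (14 ⇐ 13 ⇐ 12 ⇐ 11 and 24 ⇐ 23 ⇐ 22 ⇐ 11).** Both enones come from alcohol 11 and differ only in the ether on the C18 (≡ C7) oxygen. One bicyclic intermediate therefore supplies rings A/B and rings C/D.

**C18 carbinol (11 ⇐ 10).** The reduction has to give 18S, which becomes 7S in the left half; in the right half the centre is later oxidized away. The two flanks of the ketone (quaternary C19, methylene C17) differ enough for catalyst control.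

**Ring D (10 ⇐ 9 ⇐ 8).** The C17–C21 bond is added back to give cyclobutane 8, which has donor O20 on C21 and the acceptor carbonyl C18 on C17. Forward, this bond ionizes under a silyl Lewis acid, the cation loses H22 to give enol ether 9, and hydrogenation anti to the C15 methyl gives the trans-fused 10. Ionization and reduction are kept in separate steps because a silane with a Lewis acid would also reduce the C24 dioxolane.

**Key disconnection (8 ⇐ 7).** C15–C21 and C16–C17 are cut. This takes ring C and the cyclobutane back to a furanone with a four-atom tether to a 1,1-disubstituted alkene. The substrate is achiral because C24 is a ketal; only C15 has to be controlled, by a chiral Lewis acid on the C18 carbonyl.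

**Furanone and tether (7 ⇐ 4 + 5; 4 ⇐ 3 ⇐ 1 + 2).** The C17–C21 bond of the furanone comes from a Claisen condensation of ester 4 with hydroxy ketone 5, and O20–C21 from cyclodehydration under conditions mild enough for the ketal. The C24–C14 bond comes from acylation of allylsilane 2 by acid chloride 1; an allylmagnesium reagent would add a second time to the ketone it forms. The ketal is put on under aprotic conditions so that the alkene stays out of conjugation.

## Alternatives that were turned down

**Alternative 1:** Disconnection of O5–C6 and C10–C11 in the left bicycle A2 (rings A and B with the C7 carbinol and a C13 silyl ether), back to the open-chain diepoxide A1, which carries the C6–C7 and C4–C10 epoxides and a (trimethylsilyl)methyl group on C1.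
- Forward key step: TMSOTf or BF3·OEt2 opens the C6–C7 epoxide at its tertiary carbon, the oxygen of the C4–C10 epoxide attacks C6, and the epoxonium ion is opened at C10 by the allylsilane carbon C11; rings B and A close in one operation.
- For it: two rings, two bonds and the centres C4, C10 and C11 come from one step, C7 is carried unchanged from an epoxide, and the C1 methylene is the direct result of silyl loss. On bond economy for rings A and B and on C7 it is stronger than the chosen route, which needs a reduction for C7, an enone detour for C11 and an olefination for C1.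
- Against it: it answers only half the molecule; rings C and D, the C18 ketone and the C24 carbinol need a separate solution and a separate source of chirality. The cascade must prefer seven-membered epoxonium formation over six-membered opening at C7 and a chair over a boat for ring A. A1 needs two trisubstituted epoxides of defined configuration and a Z-trisubstituted allylsilane on one chain; an epoxidation catalyst does not tell two trisubstituted alkenes apart, so they must be introduced one after the other.
- Comparison: the chosen strategy gives up the one-step assembly of rings A and B. In its place it offers one sequence that serves both halves, one catalyst-controlled event for C10 and C15 alike, and a left half that costs seven steps from the shared alcohol 11.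

**Alternative 2:** Disconnection of C14–C15 in the ring C/D ketal A4, back to A3, a ring D enol ether (C15=C21) whose C21 side chain carries the C24 silyl ether and an allylsilane.
- Forward key step: constant-current oxidation at a carbon anode (LiClO4, MeOH/THF, 2,6-lutidine) gives the enol ether radical cation, C14 of the allylsilane bonds to C15, and methanol traps C21 as a methyl ketal while silyl loss leaves the C14 vinyl group.
- For it: the quaternary C15 and the congested C14–C15 bond form without a reagent. C14 arrives already substituted and C24 is already a protected tertiary carbinol, so neither the regiochemistry of enolization at C14 nor the facial selectivity of a methyl addition arises; on both points it is stronger than the chosen route.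
- Against it: A3 presupposes ring D as a seven-membered tetrasubstituted enol ether with the gem-dimethyl ether, a masked ketone and an enantioenriched tertiary ether at C24, so the hardest ring is only moved into the precursor. C14 and C15 are set relative to C24 across a flexible chain. C21 emerges as a ketal that still needs reduction to the trans hydrogen by silane and Lewis acid, which would also cleave the C18 dioxolane of A4. The vinyl group leaves the link to the left half to a coupling at a hindered terminus.
- Comparison: the chosen strategy buys the heteroatom pattern of ring D as a furanone and makes ring C and C15 in the same step; it pays with the enone detour at C14 and a methyl addition, both of which are governed by the axial C15 methyl.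

**Alternative 3:** Disconnection of C14–C24 in the γ-lactone A6, back to A5, a ring D oxepane with an (E)-enoate on C15 and a 3-oxobutyl chain on C21.
- Forward key step: SmI2 reduces the methyl ketone, the C24 ketyl adds to the enoate β-carbon C14 in a 6-exo closure that forms ring C, and the samarium alkoxide lactonizes onto C12.
- For it: C14 and C24 are set together, the five-membered lactone forces the C24 oxygen and C13 onto the same face (as in the target), and the tertiary carbinol needs no methyl addition. On the control of C24 relative to C14 it is stronger than the chosen route.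
- Against it: A5 already contains ring D with the quaternary C15 and the trans C15/C21 relationship, which is most of the difficulty. The ketyl must attack a neopentyl β-carbon next to the quaternary centre, where simple reduction of the ketone competes, and the lactone does not control the face of C14 relative to the C15 methyl.
- Comparison: the chosen route sets C14 and C24 in two separate steps, both directed by the C15 methyl, and in return builds ring C and the precursor of ring D from an achiral chain in one step.

Key step: step 4

Remark (catalyst): the sense of induction of an AlBr3-activated oxazaborolidine on a 3(2H)-furanone cannot be derived from existing models; it is to be established on the first run.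

Remark (numbering): compounds 8–12 and 22–24 carry the right-half locants C14–C24. From 13 on, the left series is renumbered C24→C1, C23→C2, C22→C3, C21→C4, O20→O5, C19→C6, C18→C7, C17→C8, C16→C9, C15→C10, C14→C11.

## Route

Step 1
Reactants: 1 methyl 4-chloro-4-oxobutanoate; 2 trimethyl(2-methylprop-2-en-1-yl)silane
Product: 3 methyl 6-methyl-4-oxohept-6-enoate
Conditions: AlCl3, CH2Cl2, −78 °C; cold aq NaHCO3
Reagents that add atoms: none
Why: Lewis-acid acylation of an allylsilane (SE2′): the acylium ion from 1 is attacked by the CH2 terminus of 2 and loss of the silyl group leaves the β,γ-unsaturated ketone; unlike an allylmagnesium reagent the silane does not add to the ketone it has just formed, and the cold basic quench keeps the alkene out of conjugation.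

Step 2
Reactants: 3 methyl 6-methyl-4-oxohept-6-enoate
Product: 4 methyl 3-[2-(2-methylprop-2-en-1-yl)-1,3-dioxolan-2-yl]propanoate
Conditions: (Me3SiOCH2)2, TMSOTf (cat.), CH2Cl2, −78 → −20 °C; pyridine
Reagents that add atoms: 1,2-bis(trimethylsilyloxy)ethane, C[Si](C)(C)OCCO[Si](C)(C)C
Why: Noyori ketalization under aprotic conditions at low temperature; ester and 1,1-disubstituted alkene are inert, and the alkene cannot move into conjugation once C24 is sp3.

Step 3
Reactants: 4 methyl 3-[2-(2-methylprop-2-en-1-yl)-1,3-dioxolan-2-yl]propanoate; 5 3-hydroxy-3-methylbutan-2-one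
Product: 7 2,2-dimethyl-5-{2-[2-(2-methylprop-2-en-1-yl)-1,3-dioxolan-2-yl]ethyl}furan-3(2H)-one, via hydroxy diketone 6 (not isolated)
Conditions: 5 (3 equiv), LiN(i-Pr)2 (6 equiv), THF, −78 → 0 °C; then 4, 0 °C → rt; aq NH4Cl; crude with PPTS (cat.), PhH, 4 Å sieves, 50 °C
Reagents that add atoms: none
Why: Claisen condensation of the ester with the dianion of 5, which can form an enolate only at its methyl group, followed by acid-catalysed cyclodehydration of the α′-hydroxy 1,3-diketone (hemiketal at C21, then loss of water) to the 3(2H)-furanone; PPTS over sieves is anhydrous and weak enough to leave the dioxolane in place.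

Step 4
Reactants: 7 2,2-dimethyl-5-{2-[2-(2-methylprop-2-en-1-yl)-1,3-dioxolan-2-yl]ethyl}furan-3(2H)-one
Product: 8 (15S,17R,21R)-photoadduct, a cyclobutane C15–C16–C17–C21 cis-fused both to the 2,2-dimethylfuran-3-one ring (O20, C19, C18, C17, C21) and to ring C (C15 methyl; C24 ethylene ketal)
Conditions: hν (366 nm), oxazaborolidine from α,α-bis(3,5-dimethylphenyl)prolinol and 2,4,6-trifluorophenylboronic acid activated with AlBr3 (50 mol%, catalyst enantiomer chosen for 15S), CH2Cl2 (10 mM), −75 °C
Reagents that add atoms: none
Why: Proposed new method: the closest known reaction is the enantioselective intramolecular (2+2) photocycloaddition of cyclic enones and vinylogous esters bound to an AlBr3-activated oxazaborolidine, here carried over to a 3(2H)-furanone. Coordination of the Lewis acid to the C18 carbonyl shifts the π–π* band to longer wavelength, so that at 366 nm mainly the complex absorbs and the unbound, racemic channel stays slow. After intersystem crossing the β-carbon C21 of the triplet bonds to the internal alkene carbon C15 in a 6-exo-trig closure that forms ring C and leaves a 1,4-biradical at C17 and C16; spin inversion and C16–C17 bonding then close the four-membered ring. The four-atom tether allows this straight closure through a chair-like six-membered transition state, whereas the crossed mode (C21 to C16) would need a seven-membered ring and a bridged product. The relative configuration at C15, C17 and C21 is fixed by geometry, because the cyclobutane can only be cis-fused to both the furanone and the new cyclohexane, so the achiral substrate has a single diastereomer open to it. The absolute configuration (15S) comes from the catalyst, whose aryl groups shield one face of the bound enone so that the tether folds over the other. The step needs enantioface selectivity and the regiochemistry of the first bond (the first rests on the catalyst, the second on the tether length), and since C17 and C21 are lost again in step 5, only C15 has to be set here.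

Step 5
Reactants: 8 (15S,17R,21R)-photoadduct
Product: 9 (15S)-enol ether ketone, ring D 2,2-dimethyloxepan-3-one (C18 ketone) fused at C15–C21 to ring C with a C21=C22 double bond; C15 methyl; C24 ethylene ketal
Conditions: TMSOTf (10 mol%), CH2Cl2, −78 → −20 °C; Et3N; aq NaHCO3
Reagents that add atoms: none
Why: Proposed new method: the cyclobutane has donor O20 on C21 and the acceptor carbonyl C18 on C17, so silylation of the carbonyl lets the C17–C21 bond ionize to a C18 silyl enol ether and a C21 oxocarbenium ion; this loses H22 (C15 has no hydrogen), and the released acid returns the silyl enol ether to the ketone and regenerates the catalyst, so relief of cyclobutane strain drives a net isomerization. The closest known reaction is the acid-promoted retro-aldol-type opening of β-oxygenated cyclobutyl ketones (De Mayo logic); the conditions are those under which the dioxolane was made in step 2, so the ketal should persist.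

Step 6
Reactants: 9 (15S)-enol ether ketone
Product: 10 (15S,21S)-trans-fused ring C/D ketone, 2,2-dimethyloxepan-3-one fused to ring C with C21–H anti to the C15 methyl; C24 ethylene ketal
Conditions: H2 (3 atm), Pd/C, EtOAc, Et3N (1%), rt
Reagents that add atoms: none
Why: Heterogeneous hydrogenation of the trisubstituted enol ether; hydrogen is delivered to C21 from the face opposite the axial methyl on the neighbouring C15, which gives the trans ring fusion (21S), and the amine protects the enol ether from acid hydrolysis.

Step 7
Reactants: 10 (15S,21S)-trans-fused ring C/D ketone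
Product: 11 (15S,18S,21S)-alcohol, the C18 carbinol of 10
Conditions: (R)-Me-CBS oxazaborolidine [(R)-1-methyl-3,3-diphenyltetrahydro-1H,3H-pyrrolo[1,2-c][1,3,2]oxazaborole] (0.5 equiv), BH3·SMe2, THF, −20 → 0 °C; MeOH
Reagents that add atoms: none
Why: Corey–Bakshi–Shibata reduction; the catalyst distinguishes the quaternary C19 from the methylene C17, and the (R)-catalyst should deliver hydride to give the 18S carbinol, which is the C7 configuration of the left half.

Step 8
Reactants: 11 (15S,18S,21S)-alcohol
Product: 12 (15S,18S,21S)-C18 tert-butyldimethylsilyl ether of 11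
Conditions: TBSOTf, 2,6-lutidine, CH2Cl2, −78 → 0 °C
Reagents that add atoms: tert-butyldimethylsilyl trifluoromethanesulfonate, CC(C)(C)[Si](C)(C)OS(=O)(=O)C(F)(F)F
Why: Silylation of a hindered secondary alcohol with the silyl triflate; a ketone-derived dioxolane tolerates the buffered reagent at low temperature.

Step 9
Reactants: 12 (15S,18S,21S)-silyl ether
Product: 13 (4S,7S,10S)-left-series ketone, trans-fused rings A/B with C1 ketone, C7 OTBS, C6 gem-dimethyl and C10 methyl
Conditions: PPTS, acetone/H2O (10:1), 60 °C
Reagents that add atoms: water, O
Why: Acid hydrolysis of the dioxolane; the hindered secondary silyl ether survives PPTS.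

Step 10
Reactants: 13 (4S,7S,10S)-left-series ketone
Product: 14 (4S,7S,10S)-left-series enone, 13 with a C2=C3 double bond
Conditions: LiN(i-Pr)2, THF, −78 °C; then PhS(Cl)=N-t-Bu, −78 °C
Reagents that add atoms: none
Why: Mukaiyama dehydrogenation of the lithium enolate with N-tert-butylbenzenesulfinimidoyl chloride; kinetic deprotonation favours C2 over the neopentyl C11, and only the C2 enolate can give an enone, because C10 next to C11 has no hydrogen.

Step 11
Reactants: 14 (4S,7S,10S)-left-series enone; 15 ethyl glyoxylate
Product: 18 (4S,7S,10S)-dienone ester with exocyclic C11=C12H–CO2Et (geometry not assigned), via aldol adduct 16 (not isolated), via mesylate 17 (not isolated)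
Conditions: LiN(i-Pr)2, THF, −78 °C; 15, −78 °C; aq NH4Cl; crude: MsCl, Et3N, CH2Cl2, 0 °C; DBU, rt
Reagents that add atoms: none
Why: Kinetic deprotonation of the enone can occur only at the α′ carbon C11, so the aldol addition is regiospecific; mesylation and E1cB elimination give the alkylidene, and neither its geometry nor the aldol stereocentres matter because C11 and C12 are reduced in step 12.

Step 12
Reactants: 18 (4S,7S,10S)-dienone ester
Product: 19 (4S,7S,10S,11S)-keto ester, ring A C1 ketone with equatorial CH2CO2Et on C11
Conditions: [(Ph3P)CuH]6 (0.5 equiv), PhH, H2O (3 equiv), rt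
Reagents that add atoms: none
Why: Conjugate reduction by the phosphine-stabilized copper hydride of both the ring enone and the exocyclic keto-enoate, leaving ester and silyl ether; C11 is set when its enolate is protonated on the face opposite the axial C10 methyl, which places the chain equatorial, and this is also the more stable epimer.

Step 13
Reactants: 19 (4S,7S,10S,11S)-keto ester
Product: 20 (4S,7S,10S,11R)-methylene ester, C1 exocyclic methylene
Conditions: Ph3PCH3Br, KOt-Bu, THF, 0 °C → rt
Reagents that add atoms: methyltriphenylphosphonium bromide, C[P+](c1ccccc1)(c1ccccc1)c1ccccc1.[Br-]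
Why: Wittig methylenation of the ketone; the ester is inert to the ylide, and base-induced epimerization at C11 can only lead to the equatorial epimer already in hand (the descriptor changes from S to R by priority only).

Step 14
Reactants: 20 (4S,7S,10S,11R)-methylene ester
Product: 21 (4S,7S,10S,11R)-left-half aldehyde, C13 aldehyde
Conditions: i-Bu2AlH (1.1 equiv), CH2Cl2, −78 °C; aq potassium sodium tartrate
Reagents that add atoms: none
Why: Partial reduction of the ester; the tetrahedral aluminium hemiacetal is stable at −78 °C and gives the aldehyde on work-up, while alkene and silyl ether are inert.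

Step 15
Reactants: 11 (15S,18S,21S)-alcohol
Product: 22 (15S,18S,21S)-C18 4-methoxybenzyl ether of 11
Conditions: NaH, 4-MeOC6H4CH2Cl, Bu4NI (cat.), DMF, 0 → 40 °C
Reagents that add atoms: 4-methoxybenzyl chloride, COc1ccc(CCl)cc1
Why: Williamson etherification; the basic conditions leave the ketal untouched, and the benzylic ether is orthogonal to the silyl ether of the left half.

Step 16
Reactants: 22 (15S,18S,21S)-4-methoxybenzyl ether
Product: 23 (15S,18S,21S)-right-series ketone, C24 ketone with C18 4-methoxybenzyl ether
Conditions: PPTS, acetone/H2O (10:1), 60 °C
Reagents that add atoms: water, O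
Why: Acid hydrolysis of the dioxolane; the 4-methoxybenzyl ether is stable to weak aqueous acid.

Step 17
Reactants: 23 (15S,18S,21S)-right-series ketone
Product: 24 (15S,18S,21S)-right-series enone, C22=C23 conjugated to the C24 ketone
Conditions: LiN(i-Pr)2, THF, −78 °C; then PhS(Cl)=N-t-Bu, −78 °C
Reagents that add atoms: none
Why: Mukaiyama dehydrogenation as in step 10; only the C23 enolate can lead to an enone, and the new double bond removes C23 as a site of enolization.

Step 18
Reactants: 24 (15S,18S,21S)-right-series enone; 21 (4S,7S,10S,11R)-left-half aldehyde
Product: 27 (4S,7S,10S,11R,15S,18S,21S)-dienone with exocyclic C13=C14 and ring C22=C23 both conjugated to the C24 ketone, via aldol adduct 25 (not isolated), via mesylate 26 (not isolated)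
Conditions: LiN(i-Pr)2, THF, −78 °C; 21, −78 °C; aq NH4Cl; crude: MsCl, Et3N, CH2Cl2, 0 °C; DBU, rt
Reagents that add atoms: none
Why: Aldol addition of the α′ lithium enolate of 24 (C14 is the only enolizable position) to the aldehyde, then mesylation and E1cB elimination; the C13–C14 bond joins the halves, and the aldol stereocentres disappear in the alkene.

Step 19
Reactants: 27 dienone
Product: 28 (4S,7S,10S,11R,14S,15S,18S,21S)-ketone, saturated C24 ketone with the C12–C13 bridge equatorial on C14
Conditions: [(Ph3P)CuH]6 (0.5 equiv), PhH, H2O (3 equiv), rt
Reagents that add atoms: none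
Why: Conjugate reduction of both enone double bonds by the copper hydride, which leaves the isolated C1 methylene alone; C14 is set by protonation of its enolate on the face opposite the axial C15 methyl, giving the equatorial and more stable epimer.

Step 20
Reactants: 28 ketone
Product: 29 (4S,7S,10S,11R,14S,15S,18S,21S,24R)-tertiary alcohol
Conditions: MeLi, CeCl3, THF, −78 °C
Reagents that add atoms: methyllithium, [Li]C
Why: Addition of the organocerium reagent, which is nucleophilic but weakly basic and so does not enolize the hindered ketone; the axial trajectory is blocked by the syn-axial C15 methyl, so the methyl group enters equatorially and the hydroxyl ends axial (24R).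

Step 21
Reactants: 29 tertiary alcohol
Product: 30 (4S,7S,10S,11R,14S,15S,18S,21S,24R)-diol with free C18 hydroxyl and C7 silyl ether
Conditions: DDQ, CH2Cl2/pH 7 buffer (10:1), 0 °C → rt
Reagents that add atoms: none
Why: Oxidative cleavage of the 4-methoxybenzyl ether through its benzylic cation; isolated alkene, silyl ether and tertiary alcohol are not affected.

Step 22
Reactants: 30 diol
Product: 31 (4S,7S,10S,11R,14S,15S,21S,24R)-C7 silyl ether of the target, with C18 ketone
Conditions: Dess–Martin periodinane, NaHCO3, CH2Cl2, rt
Reagents that add atoms: none
Why: Oxidation of the only secondary alcohol by the hypervalent iodine reagent; the tertiary C24 hydroxyl cannot be oxidized, and the buffer protects the methylene group from acid.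

Step 23
Reactants: 31 C7 silyl ether of the target
Product: 32 target CNP0160418.1 (4S,7S,10S,11R,14S,15S,21S,24R)
Conditions: Bu4NF, THF, 50 °C
Reagents that add atoms: none
Why: Fluoride cleavage of the silyl ether; there is no β-hydroxy ketone or other base-labile relationship in the product, and the C18 ketone has no stereocentre on either flank.

## Compound list

1 | methyl 4-chloro-4-oxobutanoate | COC(=O)CCC(Cl)=O | starting material
2 | trimethyl(2-methylprop-2-en-1-yl)silane | CC(=C)C[Si](C)(C)C | starting material
3 | methyl 6-methyl-4-oxohept-6-enoate | COC(=O)CCC(=O)CC(C)=C | intermediate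
4 | methyl 3-[2-(2-methylprop-2-en-1-yl)-1,3-dioxolan-2-yl]propanoate | COC(=O)CCC1(CC(C)=C)OCCO1 | intermediate
5 | 3-hydroxy-3-methylbutan-2-one | CC(=O)C(C)(C)O | starting material
6 | 6-hydroxy-6-methyl-1-[2-(2-methylprop-2-en-1-yl)-1,3-dioxolan-2-yl]heptane-3,5-dione | CC(C)(O)C(=O)CC(=O)CCC1(CC(C)=C)OCCO1 | intermediate (not isolated)
7 | 2,2-dimethyl-5-{2-[2-(2-methylprop-2-en-1-yl)-1,3-dioxolan-2-yl]ethyl}furan-3(2H)-one | CC1(C)OC(CCC2(OCCO2)CC(C)=C)=CC1=O | intermediate
8 | (15S,17R,21R)-photoadduct: cyclobutane cis-fused to the furanone ring and to ring C; C24 ethylene ketal | C1[C@]2(C)C[C@H]3C(=O)C(C)(C)O[C@@]23CCC14OCCO4 | intermediate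
9 | (15S)-enol ether ketone: ring D oxepan-3-one with C21=C22; C24 ethylene ketal | C1[C@]2(C)CCC(=O)C(C)(C)OC2=CCC13OCCO3 | intermediate
10 | (15S,21S)-trans-fused ring C/D ketone; C24 ethylene ketal | C1[C@]2(C)CCC(=O)C(C)(C)O[C@H]2CCC13OCCO3 | intermediate
11 | (15S,18S,21S)-alcohol (C18 carbinol of 10) | C1[C@]2(C)CC[C@H](O)C(C)(C)O[C@H]2CCC13OCCO3 | intermediate
12 | (15S,18S,21S)-C18 tert-butyldimethylsilyl ether of 11 | C1[C@]2(C)CC[C@H](O[Si](C)(C)C(C)(C)C)C(C)(C)O[C@H]2CCC13OCCO3 | intermediate
13 | (4S,7S,10S)-left-series ketone (C1 ketone, C7 OTBS) | O=C1C[C@]2(C)CC[C@H](O[Si](C)(C)C(C)(C)C)C(C)(C)O[C@H]2CC1 | intermediate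
14 | (4S,7S,10S)-left-series enone (C2=C3) | O=C1C[C@]2(C)CC[C@H](O[Si](C)(C)C(C)(C)C)C(C)(C)O[C@H]2C=C1 | intermediate
15 | ethyl glyoxylate (ethyl 2-oxoacetate) | CCOC(=O)C=O | starting material
16 | aldol adduct of 14 and 15 (CH(OH)CO2Et on C11; C11 and C12 epimers) | O=C1C(C(O)C(=O)OCC)[C@]2(C)CC[C@H](O[Si](C)(C)C(C)(C)C)C(C)(C)O[C@H]2C=C1 | intermediate (not isolated)
17 | mesylate of 16 | O=C1C(C(OS(C)(=O)=O)C(=O)OCC)[C@]2(C)CC[C@H](O[Si](C)(C)C(C)(C)C)C(C)(C)O[C@H]2C=C1 | intermediate (not isolated)
18 | (4S,7S,10S)-dienone ester (exocyclic C11=C12H–CO2Et, geometry not assigned) | O=C1C(=CC(=O)OCC)[C@]2(C)CC[C@H](O[Si](C)(C)C(C)(C)C)C(C)(C)O[C@H]2C=C1 | intermediate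
19 | (4S,7S,10S,11S)-keto ester (C1 ketone, CH2CO2Et on C11) | O=C1CC[C@@H]2OC(C)(C)[C@@H](O[Si](C)(C)C(C)(C)C)CC[C@@]2(C)[C@@H]1CC(=O)OCC | intermediate
20 | (4S,7S,10S,11R)-methylene ester | C=C1CC[C@@H]2OC(C)(C)[C@@H](O[Si](C)(C)C(C)(C)C)CC[C@@]2(C)[C@@H]1CC(=O)OCC | intermediate
21 | (4S,7S,10S,11R)-left-half aldehyde (C13 aldehyde) | C=C1CC[C@@H]2OC(C)(C)[C@@H](O[Si](C)(C)C(C)(C)C)CC[C@@]2(C)[C@@H]1CC=O | intermediate
22 | (15S,18S,21S)-C18 4-methoxybenzyl ether of 11 | C1[C@]2(C)CC[C@H](OCc3ccc(OC)cc3)C(C)(C)O[C@H]2CCC14OCCO4 | intermediate
23 | (15S,18S,21S)-right-series ketone (C24 ketone, C18 OPMB) | O=C1C[C@]2(C)CC[C@H](OCc3ccc(OC)cc3)C(C)(C)O[C@H]2CC1 | intermediate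
24 | (15S,18S,21S)-right-series enone (C22=C23) | O=C1C[C@]2(C)CC[C@H](OCc3ccc(OC)cc3)C(C)(C)O[C@H]2C=C1 | intermediate
25 | union aldol adduct (C13 carbinol; C13 and C14 epimers) | C=C1CC[C@@H]2OC(C)(C)[C@@H](O[Si](C)(C)C(C)(C)C)CC[C@@]2(C)[C@@H]1CC(O)C1[C@]2(C)CC[C@H](OCc3ccc(OC)cc3)C(C)(C)O[C@H]2C=CC1=O | intermediate (not isolated)
26 | mesylate of 25 | C=C1CC[C@@H]2OC(C)(C)[C@@H](O[Si](C)(C)C(C)(C)C)CC[C@@]2(C)[C@@H]1CC(OS(C)(=O)=O)C1[C@]2(C)CC[C@H](OCc3ccc(OC)cc3)C(C)(C)O[C@H]2C=CC1=O | intermediate (not isolated)
27 | (4S,7S,10S,11R,15S,18S,21S)-dienone (C13=C14 and C22=C23, geometry at C13=C14 not assigned) | C=C1CC[C@@H]2OC(C)(C)[C@@H](O[Si](C)(C)C(C)(C)C)CC[C@@]2(C)[C@@H]1CC=C1[C@]2(C)CC[C@H](OCc3ccc(OC)cc3)C(C)(C)O[C@H]2C=CC1=O | intermediate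
28 | (4S,7S,10S,11R,14S,15S,18S,21S)-ketone (C24 ketone) | C=C1CC[C@@H]2OC(C)(C)[C@@H](O[Si](C)(C)C(C)(C)C)CC[C@@]2(C)[C@@H]1CC[C@H]1[C@]2(C)CC[C@H](OCc3ccc(OC)cc3)C(C)(C)O[C@H]2CCC1=O | intermediate
29 | (4S,7S,10S,11R,14S,15S,18S,21S,24R)-tertiary alcohol | C=C1CC[C@@H]2OC(C)(C)[C@@H](O[Si](C)(C)C(C)(C)C)CC[C@@]2(C)[C@@H]1CC[C@H]1[C@]2(C)CC[C@H](OCc3ccc(OC)cc3)C(C)(C)O[C@H]2CC[C@@]1(C)O | intermediate
30 | (4S,7S,10S,11R,14S,15S,18S,21S,24R)-diol (C18 OH free, C7 OTBS) | C=C1CC[C@@H]2OC(C)(C)[C@@H](O[Si](C)(C)C(C)(C)C)CC[C@@]2(C)[C@@H]1CC[C@H]1[C@]2(C)CC[C@H](O)C(C)(C)O[C@H]2CC[C@@]1(C)O | intermediate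
31 | (4S,7S,10S,11R,14S,15S,21S,24R)-C7 tert-butyldimethylsilyl ether of the target | C=C1CC[C@@H]2OC(C)(C)[C@@H](O[Si](C)(C)C(C)(C)C)CC[C@@]2(C)[C@@H]1CC[C@H]1[C@]2(C)CCC(=O)C(C)(C)O[C@H]2CC[C@@]1(C)O | intermediate
32 | CNP0160418.1 (4S,7S,10S,11R,14S,15S,21S,24R) | C=C1CC[C@@H]2OC(C)(C)[C@@H](O)CC[C@@]2(C)[C@@H]1CC[C@H]1[C@]2(C)CCC(=O)C(C)(C)O[C@H]2CC[C@@]1(C)O | target

## Step count and risk

Total: 23 steps. Longest linear sequence: 20 steps (steps 1–14, then 18–23).

**Step 4 (key step, proposed new method).** Most likely failure: poor discrimination between the two enone faces. The uncomplexed furanone also absorbs weakly at the irradiation wavelength and reacts through a racemic channel, and the Lewis acid may bind or ionize the ketal instead of the carbonyl. A second danger is bonding of C21 to the terminal carbon C16 (tertiary radical, seven-membered ring) in competition with closure onto the fully substituted C15. Fallback with known chemistry, from 3 back to 8: ketalization of 3 with (2R,3R)-butane-2,3-diol gives the chiral ketal ester F1. Claisen condensation with 5 and cyclodehydration as in step 3 give the chiral ketal furanone F2. Direct irradiation at 350 nm without Lewis acid, the ordinary intramolecular enone–alkene photocycloaddition, gives two cis-fused diastereomers that differ in the configuration of the new centres relative to the C2-symmetric auxiliary; they are separated by chromatography. The 15S isomer, the chiral ketal photoadduct F3, is hydrolysed with PPTS in wet acetone to the photoadduct diketone F4. Ethylene glycol with acid catalysis then ketalizes only the unhindered C24 carbonyl and returns 8.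

**Step 5 (proposed new method).** Most likely failure: slow ionization, because the ring-fusion bond C17–C21 lies close to the plane of the carbonyl group and overlaps poorly with its π system. The silyl Lewis acid may also ionize the ketal, whose cation can be trapped within the molecule by the enol ether or silyl enol ether. Fallback with known chemistry, from 8 directly to 10: heating 8 with Bu3SnH and AIBN in benzene should add the stannyl radical to the C18 oxygen. The α-stannyloxy radical cleaves the C17–C21 bond to the tributylstannyl enol ether F5 and a tertiary, oxygen-stabilized radical at C21, which takes hydrogen from the stannane on the face away from the C15 methyl. Aqueous work-up of F5 gives 10, so that 9 and the hydrogenation are bypassed and the ketal never meets an acid.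

**Step 7.** Most likely failure: the inherent facial bias of the oxepanone (angular methyl on one face, gem-dimethyl next to the carbonyl) overriding the catalyst, so that the 18R carbinol predominates; this would spoil C7 of the left half. Fallback, from 10 back to 11: reduction with a ketoreductase selected from a screening panel for the S-configured alcohol, with NADPH recycled by isopropanol. This replaces a small-molecule catalyst that reads only the size of the two flanks by a binding pocket that holds the whole bicycle (no new compound, F0).

**Step 18.** Most likely failure: proton transfer from the α-methylene of the aldehyde to the hindered C14 enolate, and retro-aldol on warming, so that both halves are recovered unjoined. Fallback, from 21 and 24 back to 28, by alkylation in place of aldol condensation: NaBH4 reduces 21 to the left-half primary alcohol F6, and I2, PPh3 and imidazole convert it to the left-half iodide F7. The lithium enolate of 24 in THF/DMPU is alkylated by F7 on the face away from the C15 methyl to give the (14R)-alkylated enone F8, with no dehydration needed. [(Ph3P)CuH]6 reduces the ring double bond to the (14R)-ketone F9, and NaOMe in MeOH equilibrates C14 to the equatorial epimer 28.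

**Step 20.** Most likely failure: enolization of the hindered ketone in place of addition, or incomplete preference for the equatorial trajectory. Fallback, from 28 back to 29: dimethylsulfonium methylide (from Me3SI and KN(SiMe3)2) adds its methylene equatorially for the same steric reason and closes to the C24 spiro-epoxide F10 with the oxygen axial. LiEt3BH then opens the epoxide at the methylene carbon to give the methyl carbinol 29.

## Further compounds

F1 | step 4 | methyl 3-[(4R,5R)-4,5-dimethyl-2-(2-methylprop-2-en-1-yl)-1,3-dioxolan-2-yl]propanoate | COC(=O)CCC1(CC(C)=C)O[C@H](C)[C@@H](C)O1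
F2 | step 4 | 5-{2-[(4R,5R)-4,5-dimethyl-2-(2-methylprop-2-en-1-yl)-1,3-dioxolan-2-yl]ethyl}-2,2-dimethylfuran-3(2H)-one | CC1(C)OC(CCC2(CC(C)=C)O[C@H](C)[C@@H](C)O2)=CC1=O
F3 | step 4 | (15S,17R,21R)-photoadduct with the (4R,5R)-4,5-dimethyl-1,3-dioxolane at C24 | C1[C@]2(C)C[C@H]3C(=O)C(C)(C)O[C@@]23CCC14O[C@H](C)[C@@H](C)O4
F4 | step 4 | (15S,17R,21R)-photoadduct diketone (C24 ketone) | C1[C@]2(C)C[C@H]3C(=O)C(C)(C)O[C@@]23CCC1=O
F5 | step 5 | (15S,21S)-tributylstannyl enol ether of 10 (C17=C18–OSnBu3) | C1[C@]2(C)CC=C(O[Sn](CCCC)(CCCC)CCCC)C(C)(C)O[C@H]2CCC13OCCO3
F0 | step 7 | none | none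
F6 | step 18 | (4S,7S,10S,11R)-left-half primary alcohol (C13 OH) | C=C1CC[C@@H]2OC(C)(C)[C@@H](O[Si](C)(C)C(C)(C)C)CC[C@@]2(C)[C@@H]1CCO
F7 | step 18 | (4S,7S,10S,11R)-left-half iodide (C13 I) | C=C1CC[C@@H]2OC(C)(C)[C@@H](O[Si](C)(C)C(C)(C)C)CC[C@@]2(C)[C@@H]1CCI
F8 | step 18 | (14R)-alkylated enone (C13–C14 bond formed, C22=C23 retained) | C=C1CC[C@@H]2OC(C)(C)[C@@H](O[Si](C)(C)C(C)(C)C)CC[C@@]2(C)[C@@H]1CC[C@@H]1[C@]2(C)CC[C@H](OCc3ccc(OC)cc3)C(C)(C)O[C@H]2C=CC1=O
F9 | step 18 | (14R)-ketone, the C14 epimer of 28 | C=C1CC[C@@H]2OC(C)(C)[C@@H](O[Si](C)(C)C(C)(C)C)CC[C@@]2(C)[C@@H]1CC[C@@H]1[C@]2(C)CC[C@H](OCc3ccc(OC)cc3)C(C)(C)O[C@H]2CCC1=O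
F10 | step 20 | C24 spiro-epoxide of 28 (epoxide oxygen axial, syn to the C15 methyl) | C=C1CC[C@@H]2OC(C)(C)[C@@H](O[Si](C)(C)C(C)(C)C)CC[C@@]2(C)[C@@H]1CC[C@H]1[C@]2(C)CC[C@H](OCc3ccc(OC)cc3)C(C)(C)O[C@H]2CC[C@@]14OC4
A1 | alternative 1 | (Z)-diepoxy allylsilane: C13 tert-butyldiphenylsilyl ether with (4S,10S)- and (7S)-epoxides and a (trimethylsilyl)methyl group on C1 | C[Si](C)(C)C/C(CC[C@@H]1O[C@@]1(C)CC[C@@H]1OC1(C)C)=C\CCO[Si](c1ccccc1)(c1ccccc1)C(C)(C)C
A2 | alternative 1 | left bicycle with C7 carbinol and C13 tert-butyldiphenylsilyl ether | C=C1CC[C@@H]2OC(C)(C)[C@@H](O)CC[C@@]2(C)[C@@H]1CCO[Si](c1ccccc1)(c1ccccc1)C(C)(C)C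
A3 | alternative 2 | ring D enol ether (C15=C21) with C18 ethylene ketal and a C21 side chain carrying the C24 triethylsilyl ether and an (E)-allylsilane | CC1=C(CC[C@@](C)(O[Si](CC)(CC)CC)/C=C/C[Si](C)(C)C)OC(C)(C)C2(OCCO2)CC1
A4 | alternative 2 | ring C/D methyl ketal with C14 vinyl group | C=C[C@H]1[C@]2(C)CCC3(OCCO3)C(C)(C)O[C@@]2(OC)CC[C@@]1(C)O[Si](CC)(CC)CC
A5 | alternative 3 | ring D oxepane with (E)-enoate on C15 and 3-oxobutyl chain on C21; C18 ethylene ketal | COC(=O)/C=C/[C@]1(C)CCC2(OCCO2)C(C)(C)O[C@H]1CCC(C)=O
A6 | alternative 3 | ring C/D γ-lactone | O=C1C[C@H]2[C@]3(C)CCC4(OCCO4)C(C)(C)O[C@H]3CC[C@@]2(C)O1
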